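**Plan**
- Numbering: ring A carries OH at position 1, the diaryl ether oxygen at position 3 and chain carbon 14 at position 5. Ring B carries the ether oxygen at position 1, OH at positions 3 and 6, and chain carbon 1 at position 5. The bridge is chain carbons 1 to 14.
- Retrosynthesis: with the phenols as methyl ethers, the bond between chain carbons 13 and 14 is cut and an SO2 unit is set between the two carbons (22-membered sulfone). Then the bond from sulfur to chain carbon 13 (macrocyclisation), the bond between chain carbons 1 and 2 (Wittig) and the diaryl ether bond (Ullmann coupling) are cut.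
- Forward: the salicylaldehyde is brominated and methylated to the ring B bromide, CuI coupling joins ring A, and chain carbons 2 to 13 are attached by Wittig olefination and hydrogenated. The ends are turned into a primary bromide and a benzylic thioacetate, the thiolate closes the 22-membered ring, and oxidation gives the sulfone. Ramberg–Bäcklund contraction then closes the 21-membered ring.
- Enabling feature: chain carbon 14 is a benzylic methylene on position 5 of ring A. A sulfone set between chain carbons 13 and 14 therefore has an aryl-activated alpha carbon that is easily deprotonated and halogenated, and the sulfur can be extruded to leave only the carbon–carbon bond.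
- Stereochemistry: the target has no stereocentre. The alkene geometries from the Wittig and ring-contraction steps are erased by hydrogenation.

Key step: step 12

Remark on the chemistry: the Wittig alkene and the ring-contracted alkene are drawn as the isomers expected to predominate (Z and E respectively). Both geometries converge on hydrogenation, so isomer mixtures would be carried on unseparated.

**Step 1**
Reactants: 1 2-hydroxy-5-methoxybenzaldehyde
Product: 2 3-bromo-2-hydroxy-5-methoxybenzaldehyde
Conditions: Br2 (1.05 equiv), NaOAc, AcOH, rt
Reagents that add atoms: bromine, BrBr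
Why: Electrophilic aromatic bromination should go to position 3, the only free position ortho to the phenol (its para position carries OMe) and the one meta to the deactivating formyl group.

**Step 2**
Reactants: 2 3-bromo-2-hydroxy-5-methoxybenzaldehyde
Product: 3 3-bromo-2,5-dimethoxybenzaldehyde
Conditions: MeI, K2CO3, DMF, rt
Reagents that add atoms: iodomethane, CI
Why: Williamson O-methylation of an acidic ortho-formyl phenol is routine and leaves the aldehyde and aryl bromide untouched.

**Step 3**
Reactants: 3 3-bromo-2,5-dimethoxybenzaldehyde; 4 methyl 3-hydroxy-5-methoxybenzoate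
Product: 5 methyl 3-(3-formyl-2,5-dimethoxyphenoxy)-5-methoxybenzoate
Conditions: CuI (cat.), N,N-dimethylglycine·HCl (cat.), Cs2CO3, 1,4-dioxane, 90 °C
Reagents that add atoms: none
Why: Ligand-accelerated Ullmann diaryl ether coupling of an aryl bromide with an unhindered phenol should tolerate the non-enolisable aldehyde and the methyl ester under carbonate base.

**Step 4**
Reactants: 6 12-bromododecan-1-ol
Product: 7 (12-hydroxydodecyl)triphenylphosphonium bromide
Conditions: PPh3, MeCN, reflux
Reagents that add atoms: triphenylphosphine, c1ccc(cc1)P(c1ccccc1)c1ccccc1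
Why: SN2 quaternisation of PPh3 by a primary alkyl bromide is standard and the free hydroxyl does not interfere.

**Step 5**
Reactants: 7 (12-hydroxydodecyl)triphenylphosphonium bromide; 5 methyl 3-(3-formyl-2,5-dimethoxyphenoxy)-5-methoxybenzoate
Product: 9 methyl 3-[3-[(Z)-13-hydroxytridec-1-en-1-yl]-2,5-dimethoxyphenoxy]-5-methoxybenzoate, via ylide alkoxide 8 (not isolated)
Conditions: LiN(SiMe3)2 (2.1 equiv), THF, −78 to 0 °C; then 5, −78 °C to rt; aq. NH4Cl
Reagents that add atoms: none
Why: Wittig olefination of an unstabilised ylide with an aryl aldehyde is fast at low temperature, two equivalents of base cover the hydroxyl, and the lithium alkoxide is too weak a nucleophile to attack the methyl benzoate in that time.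

**Step 6**
Reactants: 9 methyl 3-[3-[(Z)-13-hydroxytridec-1-en-1-yl]-2,5-dimethoxyphenoxy]-5-methoxybenzoate
Product: 10 methyl 3-[3-(13-hydroxytridecyl)-2,5-dimethoxyphenoxy]-5-methoxybenzoate
Conditions: H2 (1 atm), Pd/C, EtOAc, rt
Reagents that add atoms: none
Why: Heterogeneous hydrogenation of a disubstituted styrenyl alkene is facile, the aryl ethers and ester are inert, and it removes the E/Z question before the long sequence.

**Step 7**
Reactants: 10 methyl 3-[3-(13-hydroxytridecyl)-2,5-dimethoxyphenoxy]-5-methoxybenzoate
Product: 11 methyl 3-[3-(13-bromotridecyl)-2,5-dimethoxyphenoxy]-5-methoxybenzoate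
Conditions: CBr4, PPh3, CH2Cl2, 0 °C
Reagents that add atoms: carbon tetrabromide, BrC(Br)(Br)Br
Why: The Appel reaction converts a primary alcohol into the bromide under neutral conditions that spare the ester and aryl ethers.

**Step 8**
Reactants: 11 methyl 3-[3-(13-bromotridecyl)-2,5-dimethoxyphenoxy]-5-methoxybenzoate
Product: 12 [3-[3-(13-bromotridecyl)-2,5-dimethoxyphenoxy]-5-methoxyphenyl]methanol
Conditions: i-Bu2AlH (2.5 equiv), CH2Cl2, −78 to 0 °C; aq. potassium sodium tartrate
Reagents that add atoms: none
Why: i-Bu2AlH reduces a methyl benzoate to the benzylic alcohol at low temperature and does not reduce an unactivated primary alkyl bromide.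

**Step 9**
Reactants: 12 [3-[3-(13-bromotridecyl)-2,5-dimethoxyphenoxy]-5-methoxyphenyl]methanol
Product: 13 S-[[3-[3-(13-bromotridecyl)-2,5-dimethoxyphenoxy]-5-methoxyphenyl]methyl] ethanethioate
Conditions: PPh3, DIAD, THF, 0 °C; then 12 and AcSH, 0 °C to rt
Reagents that add atoms: thioacetic acid, CC(=O)S
Why: Mitsunobu thioesterification activates only the benzylic alcohol, and under these neutral conditions the primary bromide should not be displaced.

**Step 10**
Reactants: 13 S-[[3-[3-(13-bromotridecyl)-2,5-dimethoxyphenoxy]-5-methoxyphenyl]methyl] ethanethioate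
Product: 15 macrocyclic benzyl alkyl sulfide (22-membered ring; trimethyl ether), via cesium thiolate 14 (not isolated)
Conditions: Cs2CO3, degassed MeOH/THF, syringe-pump addition of 13 (final ca. 1 mM), 40 °C
Reagents that add atoms: none
Why: Methanolysis of the thioacetate releases a soft cesium thiolate in low stationary concentration, and its intramolecular SN2 attack on the primary bromide is a well-precedented macrocyclic thioether formation.

**Step 11**
Reactants: 15 macrocyclic benzyl alkyl sulfide (22-membered ring; trimethyl ether)
Product: 16 macrocyclic benzyl alkyl sulfone (22-membered ring; S,S-dioxide of 15 with SO2 between chain carbons 13 and 14)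
Conditions: mCPBA (2.2 equiv), CH2Cl2, 0 °C to rt
Reagents that add atoms: 3-chloroperoxybenzoic acid, OOC(=O)c1cccc(Cl)c1
Why: Peracid oxidation of a dialkyl-type sulfide through the sulfoxide to the sulfone is reliable, and no alkene or other oxidisable group is present.

**Step 12**
Reactants: 16 macrocyclic benzyl alkyl sulfone (22-membered ring)
Product: 19 macrocyclic E styrenyl alkene (21-membered ring; trimethyl ether), via alpha-bromo sulfone 17 (not isolated), via episulfone 18 (not isolated)
Conditions: KOH/Al2O3, CBr2F2, t-BuOH/CH2Cl2, 5 °C to rt
Reagents that add atoms: none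
Why: Ramberg–Bäcklund reaction with halogenation in the same flask: the solid base deprotonates the benzylic alpha carbon (chain carbon 14), the carbanion takes bromine from CBr2F2 to give 17, deprotonation at chain carbon 13 and 1,3-displacement of bromide give episulfone 18, and cheletropic loss of SO2 leaves the double bond between chain carbons 13 and 14. The closest known reaction type is the contraction of macrocyclic benzylic sulfones to cyclophane alkenes under these one-flask conditions. The 21-membered ring arises by 3-exo-tet closure of the thiirane dioxide inside the 22-membered ring followed by SO2 extrusion, so the carbon–carbon bond forms through a three-membered transition state whose rate depends neither on ring size nor on dilution. No stereocentre is created in the product; the E geometry is expected because the acidic benzylic hydrogen lets the episulfone equilibrate to the trans isomer before SO2 is lost, and any Z isomer converges in step 13. The step needs halogenation alpha to sulfur and nowhere else, which the substrate secures because only chain carbons 13 and 14 carry acidic hydrogens (carbon 14 activated by both SO2 and ring A), while the methylene at chain carbon 1, the aryl methyl ethers and the diaryl ether are inert to KOH; halogenation at either alpha carbon leads to the same alkene.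

**Step 13**
Reactants: 19 macrocyclic E styrenyl alkene (21-membered ring; trimethyl ether)
Product: 20 tri-O-methyl ether of the target (saturated 21-membered ring)
Conditions: H2 (1 atm), Pd/C, EtOAc, rt
Reagents that add atoms: none
Why: Hydrogenation of the sulfur-free styrenyl alkene over Pd/C is routine and the aryl ethers do not undergo hydrogenolysis.

**Step 14**
Reactants: 20 tri-O-methyl ether of the target
Product: 21 CNP0393720.0 (the free triphenol)
Conditions: BBr3 (excess), CH2Cl2, −78 °C to rt; degassed H2O quench, work-up under argon
Reagents that add atoms: none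
Why: BBr3 cleaves aryl methyl ethers by bromide attack at the methyl carbon, whereas the diaryl ether offers no sp3 carbon and should survive; air is excluded because ring B is released as a hydroquinone.

**Compound list**
1 | 2-hydroxy-5-methoxybenzaldehyde | COc1ccc(O)c(C=O)c1 | starting material
2 | 3-bromo-2-hydroxy-5-methoxybenzaldehyde | COc1cc(Br)c(O)c(C=O)c1 | intermediate
3 | 3-bromo-2,5-dimethoxybenzaldehyde | COc1cc(Br)c(OC)c(C=O)c1 | intermediate
4 | methyl 3-hydroxy-5-methoxybenzoate | COC(=O)c1cc(O)cc(OC)c1 | starting material
5 | methyl 3-(3-formyl-2,5-dimethoxyphenoxy)-5-methoxybenzoate | COC(=O)c1cc(OC)cc(Oc2cc(OC)cc(C=O)c2OC)c1 | intermediate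
6 | 12-bromododecan-1-ol | OCCCCCCCCCCCCBr | starting material
7 | (12-hydroxydodecyl)triphenylphosphonium bromide | OCCCCCCCCCCCC[P+](c1ccccc1)(c1ccccc1)c1ccccc1.[Br-] | intermediate
8 | lithium 12-(triphenylphosphoranylidene)dodecan-1-olate (ylide alkoxide, not isolated) | [Li+].[O-]CCCCCCCCCCCC=P(c1ccccc1)(c1ccccc1)c1ccccc1 | intermediate
9 | methyl 3-[3-[(Z)-13-hydroxytridec-1-en-1-yl]-2,5-dimethoxyphenoxy]-5-methoxybenzoate | COC(=O)c1cc(OC)cc(Oc2cc(OC)cc(/C=C\CCCCCCCCCCCO)c2OC)c1 | intermediate
10 | methyl 3-[3-(13-hydroxytridecyl)-2,5-dimethoxyphenoxy]-5-methoxybenzoate | COC(=O)c1cc(OC)cc(Oc2cc(OC)cc(CCCCCCCCCCCCCO)c2OC)c1 | intermediate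
11 | methyl 3-[3-(13-bromotridecyl)-2,5-dimethoxyphenoxy]-5-methoxybenzoate | COC(=O)c1cc(OC)cc(Oc2cc(OC)cc(CCCCCCCCCCCCCBr)c2OC)c1 | intermediate
12 | [3-[3-(13-bromotridecyl)-2,5-dimethoxyphenoxy]-5-methoxyphenyl]methanol | OCc1cc(OC)cc(Oc2cc(OC)cc(CCCCCCCCCCCCCBr)c2OC)c1 | intermediate
13 | S-[[3-[3-(13-bromotridecyl)-2,5-dimethoxyphenoxy]-5-methoxyphenyl]methyl] ethanethioate | CC(=O)SCc1cc(OC)cc(Oc2cc(OC)cc(CCCCCCCCCCCCCBr)c2OC)c1 | intermediate
14 | cesium [3-[3-(13-bromotridecyl)-2,5-dimethoxyphenoxy]-5-methoxyphenyl]methanethiolate (not isolated) | [Cs+].[S-]Cc1cc(OC)cc(Oc2cc(OC)cc(CCCCCCCCCCCCCBr)c2OC)c1 | intermediate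
15 | macrocyclic benzyl alkyl sulfide (22-membered ring): the benzylic CH2 at position 5 of ring A (chain carbon 14) is bonded to sulfur, and sulfur to chain carbon 13 of the 13-carbon chain that starts at position 5 of ring B; the rings are joined by the ether oxygen between position 3 of ring A and position 1 of ring B; OMe at position 1 of ring A and at positions 3 and 6 of ring B | COc1cc2cc(c1)Oc1cc(OC)cc(c1OC)CCCCCCCCCCCCCSC2 | intermediate
16 | macrocyclic benzyl alkyl sulfone (22-membered ring; S,S-dioxide of 15) | COc1cc2cc(c1)Oc1cc(OC)cc(c1OC)CCCCCCCCCCCCCS(=O)(=O)C2 | intermediate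
17 | alpha-bromo sulfone, Br on the benzylic chain carbon 14 of 16 (racemic, not isolated) | COc1cc2cc(c1)Oc1cc(OC)cc(c1OC)CCCCCCCCCCCCCS(=O)(=O)C2Br | intermediate
18 | trans episulfone, thiirane 1,1-dioxide across chain carbons 13 and 14 (racemic, one enantiomer drawn, not isolated) | COc1cc2cc(c1)Oc1cc(OC)cc(c1OC)CCCCCCCCCCCC[C@H]3[C@H]2S3(=O)=O | intermediate
19 | macrocyclic E styrenyl alkene (21-membered ring): E double bond between chain carbons 13 and 14, conjugated to ring A; OMe at position 1 of ring A and at positions 3 and 6 of ring B | COc1cc2/C=C/CCCCCCCCCCCCc3cc(OC)cc(c3OC)Oc(c1)c2 | intermediate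
20 | tri-O-methyl ether of the target (saturated 21-membered ring) | COc1cc2cc(c1)Oc1cc(OC)cc(c1OC)CCCCCCCCCCCCCC2 | intermediate
21 | CNP0393720.0 | Oc1cc2cc(c1)Oc1cc(O)cc(c1O)CCCCCCCCCCCCCC2 | target

**Totals**
Total step count: 14. Longest linear sequence: 13 steps (steps 1–3 and 5–14 from compound 1; step 4 prepares the phosphonium salt on a side branch).

**Steps most likely to fail**

1. Step 12 (key step). The benzylic carbanion may be brominated twice, or the second deprotonation at the unactivated methylene of chain carbon 13 may be too slow on the solid base. Halogenated sulfone would then accumulate or decompose instead of closing to the episulfone. Fallback: set out from sulfide 15 and fix the halogen before the base step. NCS in CH2Cl2 at 0 °C should chlorinate the benzylic carbon by a Pummerer-type path to give the alpha-chloro sulfide F1. Oxidation with mCPBA gives the isolable alpha-chloro sulfone F2. KOt-Bu in THF, −78 °C to rt, then performs the classical Ramberg–Bäcklund reaction of a preformed halo sulfone through episulfone 18 and comes back to the route at alkene 19.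

2. Step 10. Intermolecular S-alkylation (oligomers) and oxidative coupling of the thiolate to disulfide may outrun closure of the 22-membered ring, because the primary bromide is a slow electrophile and the thiolate is long-lived. Fallback: reverse the polarity so that the ring closes at the far more reactive benzylic carbon, setting out from bromo alcohol 12. KSAc in DMF at rt displaces the primary bromide to give the thioacetate alcohol F3. CBr4/PPh3 converts the benzylic alcohol into the thioacetate benzylic bromide F4. Slow addition to Cs2CO3 in degassed MeOH/THF liberates the alkyl cesium thiolate F5, which is consumed quickly by the benzylic bromide and comes back to the route at sulfide 15.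

3. Step 3. Oxidative addition of copper into the ortho-methoxy-flanked bromide may be slow at 90 °C, so that protodebromination and base-induced degradation of the aldehyde compete with ether formation. Fallback: replace the aryl halide coupling by an oxidative Chan–Lam coupling at room temperature, setting out from bromide 3. Miyaura borylation (bis(pinacolato)diboron, PdCl2(dppf), KOAc, dioxane, 80 °C), which tolerates the aldehyde, gives the pinacol boronate F6. NaIO4/NH4OAc in aqueous acetone frees the boronic acid F7. Cu(OAc)2, pyridine, 4 Å molecular sieves and air in CH2Cl2 with phenol 4 then come back to the route at diaryl ether 5.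

**Further compounds**
F1 | step 12 | alpha-chloro sulfide, Cl on the benzylic chain carbon 14 of 15 (racemic) | COc1cc2cc(c1)Oc1cc(OC)cc(c1OC)CCCCCCCCCCCCCSC2Cl
F2 | step 12 | alpha-chloro sulfone, Cl on the benzylic chain carbon 14 of 16 (racemic) | COc1cc2cc(c1)Oc1cc(OC)cc(c1OC)CCCCCCCCCCCCCS(=O)(=O)C2Cl
F3 | step 10 | S-[13-[3-[3-(hydroxymethyl)-5-methoxyphenoxy]-2,5-dimethoxyphenyl]tridecyl] ethanethioate | OCc1cc(OC)cc(Oc2cc(OC)cc(CCCCCCCCCCCCCSC(C)=O)c2OC)c1
F4 | step 10 | S-[13-[3-[3-(bromomethyl)-5-methoxyphenoxy]-2,5-dimethoxyphenyl]tridecyl] ethanethioate | BrCc1cc(OC)cc(Oc2cc(OC)cc(CCCCCCCCCCCCCSC(C)=O)c2OC)c1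
F5 | step 10 | cesium 13-[3-[3-(bromomethyl)-5-methoxyphenoxy]-2,5-dimethoxyphenyl]tridecane-1-thiolate (not isolated) | BrCc1cc(OC)cc(Oc2cc(OC)cc(CCCCCCCCCCCCC[S-])c2OC)c1.[Cs+]
F6 | step 3 | 2,5-dimethoxy-3-(4,4,5,5-tetramethyl-1,3,2-dioxaborolan-2-yl)benzaldehyde | COc1cc(C=O)c(OC)c(c1)B1OC(C)(C)C(C)(C)O1
F7 | step 3 | (3-formyl-2,5-dimethoxyphenyl)boronic acid | COc1cc(C=O)c(OC)c(c1)B(O)O
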